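**Retrosynthetic overview**

1. Target 21 ⇐ bromoalkene 20 (exo-face diimide reduction sets the endo C2–Br) ⇐ 7-oxabicyclo[2.2.1]heptan-2-one 19.
2. 19 ⇐ oxetanyl α-diazo ketone 17: the oxolane O7–C1–C6–C5–C4 is made from the oxetane O7–C4–C5–C6 by insertion of the carbene carbon C1 (oxonium ylide, then [1,2]-shift), which also closes the carbocycle C1–C6.
3. Enabling feature: the bromine-bearing C2 lies next to the methyl-bearing, oxygen-bound bridgehead C1. At the ketone level C1 is an α-oxy-α-acyl carbon, i.e. the carbene carbon of a diazo ketone, and O7, C4 and the ethano bridge C5–C6 form an oxetane that lacks only C1.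
4. 17 ⇐ acid 15 ⇐ allyl oxetane 13 ⇐ chloro alcohol 12 ⇐ β-chloro ketone 11 (reagent-controlled allylation sets C4) ⇐ bromo ester 8.
5. 8 ⇐ catalytic asymmetric Diels–Alder (2 + 3), cyclopropane route to the gem-dimethyl group, axial-selective reduction, Appel inversion. Ring order: cyclohexane A, then the oxetane, then both oxolane rings of the oxabicycle in the key step.

Key step: step 13

Remark: locants C1–C7 are those of the 7-oxabicyclo[2.2.1]heptane core of the target (C1 methyl-bearing bridgehead, C2 CHBr, C3 CH2, C4 cyclohexyl-bearing bridgehead, C5–C6 ethano bridge with C6 next to C1, O7). The antipodes of the Diels–Alder catalyst and of the allylborane are assigned from the accepted transition-state models and would be confirmed by correlation before scale-up.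

**Route**

Step 1
Reactants: 1 3-methylbut-3-en-2-one
Product: 2 triisopropyl[(3-methylbuta-1,3-dien-2-yl)oxy]silane
Conditions: i-Pr3SiOTf, Et3N, CH2Cl2, 0 °C → rt
Reagents that add atoms: triisopropylsilyl trifluoromethanesulfonate, CC(C)[Si](OS(=O)(=O)C(F)(F)F)(C(C)C)C(C)C
Why: Soft enolisation and O-silylation of the methyl ketone, whose methyl group is the only enolisable position, should give the 2-silyloxy diene as in the standard preparation of such dienes.

Step 2
Reactants: 2 triisopropyl[(3-methylbuta-1,3-dien-2-yl)oxy]silane; 3 2,2,2-trifluoroethyl acrylate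
Product: 4 2,2,2-trifluoroethyl (1S)-3-methyl-4-[(triisopropylsilyl)oxy]cyclohex-3-ene-1-carboxylate
Conditions: (R)-B-(o-tolyl)-α,α-diphenylprolinol-derived oxazaborolidine·HNTf2 (10 mol%), CH2Cl2, −78 → −20 °C
Reagents that add atoms: none
Why: This is a catalytic enantioselective Diels–Alder reaction of a 2-silyloxy diene with an acrylate bound to a cationic oxazaborolidine; the silyloxy group directs the 1,4 ("para") orientation of ester and silyloxy carbon, and the catalyst should expose the Re face of Cα of the s-trans acrylate (the sense expected for simple dienes with this ester), which sets the (S) centre.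

Step 3
Reactants: 4 2,2,2-trifluoroethyl (1S)-3-methyl-4-[(triisopropylsilyl)oxy]cyclohex-3-ene-1-carboxylate
Product: 5 2,2,2-trifluoroethyl (3S)-1-methyl-6-[(triisopropylsilyl)oxy]bicyclo[4.1.0]heptane-3-carboxylate (both cyclopropane faces)
Conditions: Et2Zn, CH2I2, CH2Cl2, 0 °C → rt
Reagents that add atoms: diiodomethane, ICI
Why: Simmons–Smith cyclopropanation is fast on an electron-rich tetrasubstituted silyl enol ether and leaves the ester alone; the two cyclopropane diastereomers converge in the next step.

Step 4
Reactants: 5 2,2,2-trifluoroethyl (3S)-1-methyl-6-[(triisopropylsilyl)oxy]bicyclo[4.1.0]heptane-3-carboxylate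
Product: 6 methyl (1S)-3,3-dimethyl-4-oxocyclohexane-1-carboxylate
Conditions: HCl (1 M in MeOH), 60 °C
Reagents that add atoms: methanol, CO
Why: Acid-mediated opening of the siloxycyclopropane (protonation at the cyclopropane CH2, cleavage of its bond to the oxygen-bearing carbon) should give the second methyl group and the ketone while the activated ester is transesterified; no base is present, so the single stereocentre α to the ester is not enolised.

Step 5
Reactants: 6 methyl (1S)-3,3-dimethyl-4-oxocyclohexane-1-carboxylate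
Product: 7 methyl (1S,4R)-4-hydroxy-3,3-dimethylcyclohexane-1-carboxylate (cis, axial OH)
Conditions: LiBH(s-Bu)3, THF, −78 °C; AcOH quench at −78 °C
Reagents that add atoms: none
Why: The bulky trialkylborohydride should attack the ketone from the equatorial direction, as it does with 4,4-dimethyl-3-keto steroids, giving the axial alcohol cis to the equatorial ester; the ester survives at −78 °C and the cold acidic quench avoids lactonisation.

Step 6
Reactants: 7 methyl (1S,4R)-4-hydroxy-3,3-dimethylcyclohexane-1-carboxylate
Product: 8 methyl (1S,4S)-4-bromo-3,3-dimethylcyclohexane-1-carboxylate (trans, diequatorial)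
Conditions: CBr4, P(n-Oct)3, toluene, 70 °C
Reagents that add atoms: carbon tetrabromide, BrC(Br)(Br)Br
Why: Appel bromination with inversion should turn the axial alcohol into the equatorial bromide trans to the ester; this reaction type with a trialkylphosphine has precedent at neopentylic secondary carbinols next to a gem-dimethyl group in brominated terpenoids.

Step 7
Reactants: 8 methyl (1S,4S)-4-bromo-3,3-dimethylcyclohexane-1-carboxylate
Product: 9 (1S,4S)-4-bromo-N-methoxy-N,3,3-trimethylcyclohexane-1-carboxamide
Conditions: MeNHOMe·HCl, i-PrMgCl, THF, −20 °C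
Reagents that add atoms: N,O-dimethylhydroxylamine hydrochloride, CNOC.Cl
Why: Aminolysis of the ester by the magnesium amide gives the Weinreb amide; the equatorial neopentylic bromide has no anti-periplanar hydrogen and is inert, and any epimerisation α to the carbonyl would return the more stable trans isomer.

Step 8
Reactants: 9 (1S,4S)-4-bromo-N-methoxy-N,3,3-trimethylcyclohexane-1-carboxamide
Product: 11 1-[(1S,4S)-4-bromo-3,3-dimethylcyclohexyl]-3-chloropropan-1-one, via vinyl ketone 10 (not isolated)
Conditions: CH2=CHMgBr, THF, −20 → 0 °C; then inverse quench into HCl (2 M in Et2O), 0 °C → rt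
Reagents that add atoms: vinylmagnesium bromide, C=C[Mg]Br; hydrogen chloride, Cl
Why: Weinreb ketone synthesis stops at the ketone stage, and quenching into excess HCl keeps the liberated amine protonated while HCl adds conjugately to the vinyl ketone to give the β-chloro ketone.

Step 9
Reactants: 11 1-[(1S,4S)-4-bromo-3,3-dimethylcyclohexyl]-3-chloropropan-1-one
Product: 12 (3R)-3-[(1S,4S)-4-bromo-3,3-dimethylcyclohexyl]-1-chlorohex-5-en-3-ol
Conditions: B-allyl-10-phenyl-9-borabicyclo[3.3.2]decane (Si-face-selective antipode, 1.3 equiv), Et2O, −78 °C; then NaOH, MeOH/H2O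
Reagents that add atoms: B-allyl-10-phenyl-9-borabicyclo[3.3.2]decane, C=CCB1C(c2ccccc2)C2CCCC1CCC2
Why: Reagent-controlled asymmetric allylboration of a ketone through a closed chair transition state should distinguish the secondary cyclohexyl group from the primary CH2CH2Cl arm and deliver allyl to the Si face, setting the (R) carbinol that becomes C4; the remote ring stereocentres exert no bias and a minor epimer would be removed by chromatography.

Step 10
Reactants: 12 (3R)-3-[(1S,4S)-4-bromo-3,3-dimethylcyclohexyl]-1-chlorohex-5-en-3-ol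
Product: 13 (2R)-2-[(1S,4S)-4-bromo-3,3-dimethylcyclohexyl]-2-(prop-2-en-1-yl)oxetane
Conditions: KOt-Bu, THF, 0 °C → rt
Reagents that add atoms: none
Why: Intramolecular Williamson etherification (4-exo-tet) of the tertiary alkoxide on the primary chloride, helped by the fully substituted carbinol carbon, should close the oxetane without touching the C–O bond of the stereocentre.

Step 11
Reactants: 13 (2R)-2-[(1S,4S)-4-bromo-3,3-dimethylcyclohexyl]-2-(prop-2-en-1-yl)oxetane
Product: 15 2-{(2S)-2-[(1S,4S)-4-bromo-3,3-dimethylcyclohexyl]oxetan-2-yl}acetic acid, via oxetanyl acetaldehyde 14 (not isolated)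
Conditions: O3, CH2Cl2, −78 °C; PPh3; then NaClO2, NaH2PO4, 2-methyl-2-butene, t-BuOH/H2O, 0 °C
Reagents that add atoms: ozone, [O-][O+]=O; sodium chlorite, [Na+].[O-]Cl=O
Why: Ozonolysis of the terminal alkene and buffered Pinnick oxidation of the crude aldehyde are mild enough for the oxetane and the alkyl bromide; the acid is used at once because oxetanyl acids can isomerise to lactones.

Step 12
Reactants: 15 2-{(2S)-2-[(1S,4S)-4-bromo-3,3-dimethylcyclohexyl]oxetan-2-yl}acetic acid
Product: 17 3-diazo-1-{(2S)-2-[(1S,4S)-4-bromo-3,3-dimethylcyclohexyl]oxetan-2-yl}butan-2-one, via mixed carbonic anhydride 16 (not isolated)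
Conditions: i-BuOCOCl, Et3N, THF, −20 °C; then CH3CHN2 (ethereal solution from N-ethyl-N-nitrosourea/KOH), −20 → 0 °C
Reagents that add atoms: diazoethane, CC=[N+]=[N-]
Why: Acylation of diazoethane by a mixed carbonic anhydride (Arndt–Eistert-type diazo ketone synthesis) avoids the acid chloride and free HCl, which would open the oxetane, and places the methyl group on the diazo carbon.

Step 13
Reactants: 17 3-diazo-1-{(2S)-2-[(1S,4S)-4-bromo-3,3-dimethylcyclohexyl]oxetan-2-yl}butan-2-one
Product: 19 (1R,4S)-4-[(1S,4S)-4-bromo-3,3-dimethylcyclohexyl]-1-methyl-7-oxabicyclo[2.2.1]heptan-2-one, via bicyclic oxonium ylide 18 (not isolated)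
Conditions: Cu(CF3COCHCOCF3)2 (5 mol%), CH2Cl2, reflux, slow addition of 17 by syringe pump (high dilution)
Reagents that add atoms: none
Why: Proposed new method: copper-mediated loss of N2 from 17 gives an electrophilic carbenoid at C1, the oxetane oxygen O7 adds to it (closure of the five-membered ring O7–C4–C3–C2–C1, the preferred ring size in oxonium ylide formation) to give ylide 18, and a Stevens [1,2]-shift then moves C6 from O7 to C1 by O7–C6 homolysis and recombination of the tethered radical pair, so that the oxetane O7–C4–C5–C6 is enlarged by one atom to the oxolane O7–C1–C6–C5–C4 and the carbocycle C1–C6 is closed in the same event. The closest known reaction types are the copper- or rhodium-catalysed one-carbon ring expansion of oxetanes to oxolanes by diazo carbonyl compounds (intermolecular) and the [1,2]-shift of bicyclic oxonium ylides from diazo ketones tethered to five- and six-membered cyclic ethers, which gives oxygen-bridged carbocycles; a tethered oxetane leading to a [2.2.1] oxabicycle is the untested combination. C4 keeps its configuration because none of its four bonds is broken, and the new quaternary centre C1 is set by the tether alone, since C6 stays attached through C5 to C4 on the side of O7, so only the cis-bridged (1R,4S) ketone can form. The first selectivity needed is ylide formation over 1,2-hydride shift from the methyl group and over 1,5-insertion into the tertiary C–H of ring A; the exposed, basic oxetane oxygen placed for five-ring closure and an electron-poor copper catalyst that favours ylide chemistry should secure it, in line with α-methyl diazo ketones that are known to form cyclic carbonyl ylides without hydride shift. The second is migration of the exocyclic C6 and not of the ring-fusion carbon C4: the O7–C6 bond is nearly parallel to the enolate-type p orbital at C1 while O7–C4 lies in the plane of the five-membered ring, and C4 migration would give a strained cyclobutanone, so stereoelectronics and product strain both point to C6, with release of oxetane strain driving the shift ahead of β-elimination.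

Step 14
Reactants: 19 (1R,4S)-4-[(1S,4S)-4-bromo-3,3-dimethylcyclohexyl]-1-methyl-7-oxabicyclo[2.2.1]heptan-2-one
Product: 20 (1R,4R)-2-bromo-4-[(1S,4S)-4-bromo-3,3-dimethylcyclohexyl]-1-methyl-7-oxabicyclo[2.2.1]hept-2-ene
Conditions: (PhO)3P, Br2, Et3N, CH2Cl2, −60 °C → reflux
Reagents that add atoms: bromine, BrBr
Why: The triphenyl phosphite–bromine reagent converts enolisable ketones into vinyl bromides by O-phosphonium activation, bromide addition and loss of HBr; the only α-hydrogens are on C3 (the other α-carbon is the quaternary bridgehead C1), so one regioisomer is possible.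

Step 15
Reactants: 20 (1R,4R)-2-bromo-4-[(1S,4S)-4-bromo-3,3-dimethylcyclohexyl]-1-methyl-7-oxabicyclo[2.2.1]hept-2-ene
Product: 21 (1R,2R,4S)-2-bromo-4-[(1S,4S)-4-bromo-3,3-dimethylcyclohexyl]-1-methyl-7-oxabicyclo[2.2.1]heptane
Conditions: KO2CN=NCO2K (excess, in portions), AcOH, MeOH/CH2Cl2, 0 °C → rt
Reagents that add atoms: none
Why: Diimide transfers two hydrogens syn to the strained bicyclic alkene from the exo face (the side of the oxygen bridge, the general rule for norbornenes and 7-oxanorbornenes), which places hydrogen exo and bromine endo at C2 (2R); no metal is present, so neither C–Br bond is hydrogenolysed.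

**Compound list**

1 | 3-methylbut-3-en-2-one | CC(=O)C(C)=C | starting material
2 | triisopropyl[(3-methylbuta-1,3-dien-2-yl)oxy]silane | C=C(O[Si](C(C)C)(C(C)C)C(C)C)C(C)=C | intermediate
3 | 2,2,2-trifluoroethyl acrylate | C=CC(=O)OCC(F)(F)F | starting material
4 | 2,2,2-trifluoroethyl (1S)-3-methyl-4-[(triisopropylsilyl)oxy]cyclohex-3-ene-1-carboxylate | CC1=C(O[Si](C(C)C)(C(C)C)C(C)C)CC[C@H](C(=O)OCC(F)(F)F)C1 | intermediate
5 | 2,2,2-trifluoroethyl (3S)-1-methyl-6-[(triisopropylsilyl)oxy]bicyclo[4.1.0]heptane-3-carboxylate | CC12CC1(O[Si](C(C)C)(C(C)C)C(C)C)CC[C@H](C(=O)OCC(F)(F)F)C2 | intermediate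
6 | methyl (1S)-3,3-dimethyl-4-oxocyclohexane-1-carboxylate | CC1(C)C[C@@H](C(=O)OC)CCC1=O | intermediate
7 | methyl (1S,4R)-4-hydroxy-3,3-dimethylcyclohexane-1-carboxylate | CC1(C)C[C@@H](C(=O)OC)CC[C@H]1O | intermediate
8 | methyl (1S,4S)-4-bromo-3,3-dimethylcyclohexane-1-carboxylate | CC1(C)C[C@@H](C(=O)OC)CC[C@@H]1Br | intermediate
9 | (1S,4S)-4-bromo-N-methoxy-N,3,3-trimethylcyclohexane-1-carboxamide | CC1(C)C[C@@H](C(=O)N(C)OC)CC[C@@H]1Br | intermediate
10 | 1-[(1S,4S)-4-bromo-3,3-dimethylcyclohexyl]prop-2-en-1-one | CC1(C)C[C@@H](C(=O)C=C)CC[C@@H]1Br | intermediate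
11 | 1-[(1S,4S)-4-bromo-3,3-dimethylcyclohexyl]-3-chloropropan-1-one | CC1(C)C[C@@H](C(=O)CCCl)CC[C@@H]1Br | intermediate
12 | (3R)-3-[(1S,4S)-4-bromo-3,3-dimethylcyclohexyl]-1-chlorohex-5-en-3-ol | CC1(C)C[C@@H]([C@@](O)(CC=C)CCCl)CC[C@@H]1Br | intermediate
13 | (2R)-2-[(1S,4S)-4-bromo-3,3-dimethylcyclohexyl]-2-(prop-2-en-1-yl)oxetane | CC1(C)C[C@@H]([C@@]2(CC=C)CCO2)CC[C@@H]1Br | intermediate
14 | 2-{(2S)-2-[(1S,4S)-4-bromo-3,3-dimethylcyclohexyl]oxetan-2-yl}acetaldehyde | CC1(C)C[C@@H]([C@@]2(CC=O)CCO2)CC[C@@H]1Br | intermediate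
15 | 2-{(2S)-2-[(1S,4S)-4-bromo-3,3-dimethylcyclohexyl]oxetan-2-yl}acetic acid | CC1(C)C[C@@H]([C@@]2(CC(=O)O)CCO2)CC[C@@H]1Br | intermediate
16 | 2-{(2S)-2-[(1S,4S)-4-bromo-3,3-dimethylcyclohexyl]oxetan-2-yl}acetic (2-methylpropyl carbonic) anhydride | CC1(C)C[C@@H]([C@@]2(CC(=O)OC(=O)OCC(C)C)CCO2)CC[C@@H]1Br | intermediate
17 | 3-diazo-1-{(2S)-2-[(1S,4S)-4-bromo-3,3-dimethylcyclohexyl]oxetan-2-yl}butan-2-one | CC1(C)C[C@@H]([C@@]2(CC(=O)C(C)=[N+]=[N-])CCO2)CC[C@@H]1Br | intermediate
18 | (5S)-5-[(1S,4S)-4-bromo-3,3-dimethylcyclohexyl]-2-methyl-3-oxo-1-oxoniabicyclo[3.2.0]heptan-2-ide | CC1(C)C[C@@H]([C@@]23CC[O+]2[C-](C)C(=O)C3)CC[C@@H]1Br | intermediate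
19 | (1R,4S)-4-[(1S,4S)-4-bromo-3,3-dimethylcyclohexyl]-1-methyl-7-oxabicyclo[2.2.1]heptan-2-one | CC1(C)C[C@@H]([C@@]23CC[C@@](C)(O2)C(=O)C3)CC[C@@H]1Br | intermediate
20 | (1R,4R)-2-bromo-4-[(1S,4S)-4-bromo-3,3-dimethylcyclohexyl]-1-methyl-7-oxabicyclo[2.2.1]hept-2-ene | CC1(C)C[C@@H]([C@@]23CC[C@@](C)(O2)C(Br)=C3)CC[C@@H]1Br | intermediate
21 | (1R,2R,4S)-2-bromo-4-[(1S,4S)-4-bromo-3,3-dimethylcyclohexyl]-1-methyl-7-oxabicyclo[2.2.1]heptane | CC1(C)C[C@@H]([C@@]23CC[C@@](C)(O2)[C@H](Br)C3)CC[C@@H]1Br | target

**Totals and risks**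

Total step count: 15. Longest linear sequence: 15 steps (1 → 21).

Steps most likely to fail:

Step 13 (proposed new method). The carbenoid may undergo 1,2-hydride shift to a vinyl ketone or insert into the tertiary C–H of ring A before the ylide forms, or the ylide may shift the ring-fusion carbon or undergo β-elimination in place of the C6 shift. The fallback uses only known chemistry, sets out from Weinreb amide 9 and returns at the target 21. Amide 9 is treated with (3-methylbut-3-en-1-yl)magnesium bromide (THF, 0 °C) to give 1-[(1S,4S)-4-bromo-3,3-dimethylcyclohexyl]-4-methylpent-4-en-1-one F1. The same allylborane antipode as in step 9 (Si-face delivery) converts it into (4S)-4-[(1S,4S)-4-bromo-3,3-dimethylcyclohexyl]-7-methylocta-1,7-dien-4-ol F2. Ring-closing metathesis (second-generation Grubbs catalyst, CH2Cl2, 40 °C) gives (1S)-1-[(1S,4S)-4-bromo-3,3-dimethylcyclohexyl]-4-methylcyclohex-3-en-1-ol F3. N-Bromosuccinimide (CH2Cl2, 0 °C) then effects bromoetherification: the tertiary hydroxyl adds to the methyl-bearing alkene carbon anti to the bromonium ion, which gives the endo bromide and hence 21 directly.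

Step 6. Backside attack at the neopentylic carbon may lose out to elimination from the axial oxyphosphonium ion or to a Wagner–Meerwein methyl shift, and slow substitution may allow lactonisation of 7. The fallback sets out from 7 and returns at 9. Alcohol 7 is lactonised on purpose (cat. TsOH, toluene, reflux, removal of MeOH) to (1R,4S)-6,6-dimethyl-2-oxabicyclo[2.2.2]octan-3-one F4. Alkyl–oxygen cleavage of this strained lactone by bromide with inversion at the carbinol carbon (HBr in AcOH, 60 °C) should give (1S,4S)-4-bromo-3,3-dimethylcyclohexane-1-carboxylic acid F5. Amide coupling with MeNHOMe·HCl (EDC·HCl, N-methylmorpholine, CH2Cl2) then gives 9.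

Step 14. The bromophosphonium reagent and the α-bromo cation on the way to the alkene may trigger opening of the oxygen bridge or a skeletal shift. The fallback sets out from 19 and returns at 20. Kinetic enolisation with in situ trapping (KN(SiMe3)2, PhNTf2, THF, −78 °C) gives (1R,4R)-4-[(1S,4S)-4-bromo-3,3-dimethylcyclohexyl]-1-methyl-7-oxabicyclo[2.2.1]hept-2-en-2-yl trifluoromethanesulfonate F6. Palladium-catalysed exchange of triflate for bromide (Pd2(dba)3, t-BuBrettPhos, KBr, toluene, 100 °C) then gives 20 without a cationic intermediate.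

**Further compounds**

F1 | step 13 | 1-[(1S,4S)-4-bromo-3,3-dimethylcyclohexyl]-4-methylpent-4-en-1-one | CC1(C)C[C@@H](C(=O)CCC(C)=C)CC[C@@H]1Br
F2 | step 13 | (4S)-4-[(1S,4S)-4-bromo-3,3-dimethylcyclohexyl]-7-methylocta-1,7-dien-4-ol | CC1(C)C[C@@H]([C@@](O)(CC=C)CCC(C)=C)CC[C@@H]1Br
F3 | step 13 | (1S)-1-[(1S,4S)-4-bromo-3,3-dimethylcyclohexyl]-4-methylcyclohex-3-en-1-ol | CC1(C)C[C@@H]([C@@]2(O)CC=C(C)CC2)CC[C@@H]1Br
F4 | step 6 | (1R,4S)-6,6-dimethyl-2-oxabicyclo[2.2.2]octan-3-one | CC1(C)C[C@@H]2CC[C@H]1OC2=O
F5 | step 6 | (1S,4S)-4-bromo-3,3-dimethylcyclohexane-1-carboxylic acid | CC1(C)C[C@@H](C(=O)O)CC[C@@H]1Br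
F6 | step 14 | (1R,4R)-4-[(1S,4S)-4-bromo-3,3-dimethylcyclohexyl]-1-methyl-7-oxabicyclo[2.2.1]hept-2-en-2-yl trifluoromethanesulfonate | CC1(C)C[C@@H]([C@@]23CC[C@@](C)(O2)C(OS(=O)(=O)C(F)(F)F)=C3)CC[C@@H]1Br
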